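**Remarks.** Locants C1–C15 and α/β follow the elemanolide numbering of the target: cyclohexane ring C5–C10; C1=C2 vinyl and C14H2O on the quaternary C10; C4(=C3H2)–C15H2O on C5; lactone carbons C11(=C13H2)–C12 between C7 and O–C6; β is the ring face that carries C14. The senses of induction of the three chiral catalysts (steps 3, 7, 12) are assigned by analogy with the parent acrolein, cyclohexenone and butenolide cases; the antipodal ligand would be used if an assignment proved reversed.

**Retrosynthetic overview**
1. Target ⇐ desilylation/acetylation of the tris-silylated α-methylene lactone 21 ⇐ Mannich elimination ⇐ copper hydride 1,4-reduction/aminomethylation of butenolide 17, which sets H-7 on a trigonal C7.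
2. Butenolide 17 ⇐ domino O-acylation/intramolecular Wittig olefination of α-hydroxy ketone 14 with (triphenylphosphoranylidene)ketene; the γ-lactone ring is closed last, by the C7–C11 bond.
3. Enabling feature: in the cyclohexane ring C7 is flanked by the two oxygen-bearing carbons C6 and C8 (a reduced dihydroxyacetone unit). At the ketone level C7 is the only ring carbonyl, both α-carbons are hydroxylated from the open α-face, and the C6 oxygen tethers the ylide carbon C11 five atoms from C7=O.
4. Ketone 11 ⇐ rhodium-catalysed asymmetric conjugate alkenylation (C5–C4) of enone 7 ⇐ enantioselective Diels–Alder reaction (C5–C10 and C8–C9 bonds; C10 quaternary centre).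
5. Ring order: cyclohexane first (Diels–Alder), γ-lactone last (C7–C11).

Key step: step 11

**Route**

Step 1
Reactants: 1 2-methylenepropane-1,3-diol
Product: 2 2-{[(tert-butyldiphenylsilyl)oxy]methyl}prop-2-en-1-ol
Conditions: NaH (1.0 equiv), THF, 0 °C; then TBDPSCl (1.0 equiv), 0 °C → rt
Reagents that add atoms: tert-butyl(chloro)diphenylsilane, CC(C)(C)[Si](Cl)(c1ccccc1)c1ccccc1
Why: O-silylation of the mono-sodium alkoxide of a symmetric diol should give the mono-ether; no stereocentre is involved.

Step 2
Reactants: 2 2-{[(tert-butyldiphenylsilyl)oxy]methyl}prop-2-en-1-ol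
Product: 3 2-{[(tert-butyldiphenylsilyl)oxy]methyl}prop-2-enal
Conditions: activated MnO2 (excess), CH2Cl2, rt
Reagents that add atoms: none
Why: Manganese dioxide oxidation of a primary allylic alcohol should stop cleanly at the 2-substituted acrolein.

Step 3
Reactants: 3 2-{[(tert-butyldiphenylsilyl)oxy]methyl}prop-2-enal; 4 (1E)-3-[(tert-butyldimethylsilyl)oxy]-N,N-dimethylbuta-1,3-dien-1-amine
Product: 5 endo cycloadduct 2-(dimethylamino)-4-[(tert-butyldimethylsilyl)oxy]-1-{[(tert-butyldiphenylsilyl)oxy]methyl}cyclohex-3-ene-1-carbaldehyde (NMe2 cis to CHO; quaternary centre as in 7)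
Conditions: [Cr(salen)]SbF6 (5 mol%, trivalent chromium; salen = (1R,2R)-N,N′-bis(3,5-di-tert-butylsalicylidene)cyclohexane-1,2-diaminate, enantiomer giving (R)-7), 4 Å MS, CH2Cl2, −40 °C
Reagents that add atoms: none
Why: In this catalytic enantioselective Diels–Alder reaction the amino-bearing diene terminus bonds to the formyl-bearing carbon (C5–C10) and the CH2 terminus to the dienophile CH2 (C8–C9), endo, while the chiral chromium Lewis acid on the aldehyde screens one enantioface and so sets the C10 quaternary stereocentre.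

Step 4
Reactants: 5 endo cycloadduct
Product: 7 (R)-4-{[(tert-butyldiphenylsilyl)oxy]methyl}-4-ethenylcyclohex-2-en-1-one, via vinyl cycloadduct 6 (not isolated)
Conditions: Ph3PCH3Br, KHMDS, THF, −78 → 0 °C; then 1 M HCl, THF, 0 °C
Reagents that add atoms: methyltriphenylphosphonium bromide, C[P+](c1ccccc1)(c1ccccc1)c1ccccc1.[Br-]
Why: Wittig methylenation of the non-enolisable aldehyde installs the C1=C2 vinyl group, and aqueous acid then hydrolyses the silyl enol ether and eliminates dimethylamine (β-elimination) to the enone; C10 is untouched.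

Step 5
Reactants: 8 2-bromoprop-2-en-1-ol
Product: 9 tert-butyl[(2-bromoprop-2-en-1-yl)oxy]dimethylsilane
Conditions: TBSCl, imidazole, CH2Cl2, 0 °C → rt
Reagents that add atoms: tert-butyl(chloro)dimethylsilane, CC(C)(C)[Si](C)(C)Cl
Why: Standard imidazole-mediated silylation of a primary alcohol.

Step 6
Reactants: 9 tert-butyl[(2-bromoprop-2-en-1-yl)oxy]dimethylsilane
Product: 10 tert-butyldimethyl{[2-(4,4,5,5-tetramethyl-1,3,2-dioxaborolan-2-yl)prop-2-en-1-yl]oxy}silane
Conditions: t-BuLi (2.1 equiv), Et2O, −78 °C; then 2-isopropoxy-4,4,5,5-tetramethyl-1,3,2-dioxaborolane, −78 °C → rt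
Reagents that add atoms: 2-isopropoxy-4,4,5,5-tetramethyl-1,3,2-dioxaborolane, CC(C)OB1OC(C)(C)C(C)(C)O1
Why: Bromine–lithium exchange at −78 °C, where the β-silyloxy vinyllithium should not eliminate to allene, followed by borate trapping gives the alkenylboronate.

Step 7
Reactants: 7 (R)-4-{[(tert-butyldiphenylsilyl)oxy]methyl}-4-ethenylcyclohex-2-en-1-one; 10 alkenylboronate
Product: 11 (3S,4R)-4-{[(tert-butyldiphenylsilyl)oxy]methyl}-3-{3-[(tert-butyldimethylsilyl)oxy]prop-1-en-2-yl}-4-ethenylcyclohexan-1-one (C7 ketone; C5 side chain β, cis to C14)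
Conditions: [Rh(OH)((S)-BINAP)]2 (3 mol%), KOH (0.1 equiv), 1,4-dioxane/H2O 10:1, 50 °C
Reagents that add atoms: none
Why: In this Hayashi–Miyaura asymmetric 1,4-addition the alkenylrhodium species adds to C5; because the two C10 substituents are of similar size, the face is left to the catalyst, and (S)-BINAP should deliver the group to the β-face by analogy with cyclohex-2-enone.

Step 8
Reactants: 11 ketone
Product: 12 8α-hydroxy derivative of ketone 11 (OH on the CH2 carbon between C7 and C9, trans to C14)
Conditions: LDA (1.1 equiv), THF, −78 °C; then 2-(phenylsulfonyl)-3-phenyloxaziridine, −78 °C; AcOH quench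
Reagents that add atoms: 2-(phenylsulfonyl)-3-phenyloxaziridine, O=S(=O)(c1ccccc1)N1OC1c1ccccc1
Why: Kinetic deprotonation should occur at C8, the α-methylene remote from the branched C5, and the oxaziridine should hydroxylate the enolate from the α-face because the β-face is screened by the axial C14H2OTBDPS group (1,3 to C8).

Step 9
Reactants: 12 8α-hydroxy ketone
Product: 13 8α-triethylsilyl ether of 12
Conditions: TESOTf, 2,6-lutidine, CH2Cl2, −78 °C
Reagents that add atoms: triethylsilyl trifluoromethanesulfonate, CC[Si](CC)(CC)OS(=O)(=O)C(F)(F)F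
Why: Silyl triflate protection of the hindered α-hydroxy ketone under non-enolising conditions keeps the C8 configuration.

Step 10
Reactants: 13 8α-silyloxy ketone
Product: 14 6α-hydroxy-8α-(triethylsilyloxy) ketone (6-OH trans to the C5 side chain)
Conditions: LDA (1.1 equiv), THF, −78 °C; then 2-(phenylsulfonyl)-3-phenyloxaziridine, −78 °C; AcOH quench at −78 °C
Reagents that add atoms: 2-(phenylsulfonyl)-3-phenyloxaziridine, O=S(=O)(c1ccccc1)N1OC1c1ccccc1
Why: Only the C6 methylene remains kinetically acidic, and enolate hydroxylation should occur anti to the adjacent C5 substituent and to axial C14, giving the 6α-alcohol; the cold quench avoids silyl migration.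

Step 11
Reactants: 14 6α-hydroxy-8α-(triethylsilyloxy) ketone; 15 (triphenylphosphoranylidene)ketene
Product: 17 fused butenolide (7(11)-en-12,6α-olide with 8α-OTES, 15-OTBS, 14-OTBDPS), via ester ylide 16 (not isolated)
Conditions: toluene, 90 °C
Reagents that add atoms: none
Why: The only free hydroxyl of 14 (C6–OH) adds across the C=C of the cumulated ylide to give the ester-stabilised ylide 16, whose carbon C11 then olefinates the neighbouring C7 ketone through an oxaphosphetane, expelling triphenylphosphine oxide and closing the ring O–C6–C7–C11–C12 by the C7–C11 bond (as C7=C11). The closest known reaction type is the domino addition/Wittig annulation of α-hydroxy ketones with ketenylidenetriphenylphosphorane to butenolides. The ring closes in the 5-exo-trig mode, ylide carbon onto ketone carbon, with the carbonyl oxygen leaving as phosphine oxide. No stereocentre is created: C7 is made trigonal on purpose, because a five-membered closure from the C6 oxygen onto a tetrahedral C7 would be expected to give only the cis ring fusion, whereas the alkylidene lactone leaves H-7 to be delivered afterwards from the α-face. The step needs chemoselectivity, which is secured by there being one free OH and one ketone (the C8, C14 and C15 oxygens are silylated), and retention of the C6 and C8 α-oxy-ketone centres, which the neutral, base-free conditions should ensure.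

Step 12
Reactants: 17 fused butenolide
Product: 19 13-(dimethylamino)-11,13-dihydro trans-lactone (7αH; C11 epimers; silyl groups as in 17), via silyl ketene acetal 18 (not isolated)
Conditions: Cu(OAc)2 (5 mol%), p-tol-BINAP (5 mol%, enantiomer matched to α-face delivery), (EtO)2MeSiH (2 equiv), toluene, 0 °C; then CH2=NMe2+ I−, CH2Cl2, rt; aq. NaHCO3
Reagents that add atoms: N,N-dimethylmethyleneiminium iodide, C=[N+](C)C.[I-]
Why: Ligand-controlled copper hydride 1,4-reduction of the β-substituted butenolide should deliver hydride to C7 along the axial α-trajectory so that C11 becomes equatorial (β, trans-fused lactone), and the resulting silyl ketene acetal is aminomethylated in a Mannich reaction without strong base; the C11 configuration is immaterial.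

Step 13
Reactants: 19 Mannich base
Product: 21 8α-(triethylsilyloxy)-15-(tert-butyldimethylsilyloxy)-14-(tert-butyldiphenylsilyloxy)elema-1,3,11(13)-trien-12,6α-olide, via ammonium iodide 20 (not isolated)
Conditions: MeI, MeOH, rt; then aq. NaHCO3, EtOAc, rt
Reagents that add atoms: none
Why: Quaternisation followed by mild-base Hofmann-type elimination of the β-ammonio lactone unveils the exocyclic C11=C13 methylene without touching C7.

Step 14
Reactants: 21 tris-silylated α-methylene lactone
Product: 22 8α,15-dihydroxy-14-(tert-butyldiphenylsilyloxy)elema-1,3,11(13)-trien-12,6α-olide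
Conditions: CSA (0.2 equiv), MeOH/CH2Cl2 1:1, 0 °C → rt
Reagents that add atoms: none
Why: Acid-catalysed methanolysis should remove the secondary TES and primary allylic TBS ethers while the far more acid-stable neopentyl TBDPS ether survives.

Step 15
Reactants: 22 8α,15-diol
Product: 23 8α,15-diacetoxy-14-(tert-butyldiphenylsilyloxy)elema-1,3,11(13)-trien-12,6α-olide
Conditions: Ac2O, pyridine, DMAP (cat.), CH2Cl2, 0 °C
Reagents that add atoms: acetic anhydride, CC(=O)OC(C)=O
Why: Standard acetylation of both free hydroxyls, with retention at C8.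

Step 16
Reactants: 23 diacetate
Product: 24 CNP0240658.1, 8α,15-diacetoxy-14-hydroxyelema-1,3,11(13)-trien-12,6α-olide
Conditions: HF·pyridine, THF/pyridine, 0 °C → rt
Reagents that add atoms: none
Why: Buffered fluoride cleavage of the TBDPS ether frees the C14 primary alcohol under conditions that should leave the acetates and the α-methylene lactone intact.

**Compound list**
1 | 2-methylenepropane-1,3-diol | C=C(CO)CO | starting material
2 | 2-{[(tert-butyldiphenylsilyl)oxy]methyl}prop-2-en-1-ol | C=C(CO)CO[Si](c1ccccc1)(c1ccccc1)C(C)(C)C | intermediate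
3 | 2-{[(tert-butyldiphenylsilyl)oxy]methyl}prop-2-enal | C=C(C=O)CO[Si](c1ccccc1)(c1ccccc1)C(C)(C)C | intermediate
4 | (1E)-3-[(tert-butyldimethylsilyl)oxy]-N,N-dimethylbuta-1,3-dien-1-amine | CN(C)/C=C/C(=C)O[Si](C)(C)C(C)(C)C | starting material
5 | endo cycloadduct (aldehyde, silyl enol ether, NMe2 cis to CHO) | O=C[C@]1(CO[Si](c2ccccc2)(c2ccccc2)C(C)(C)C)CCC(O[Si](C)(C)C(C)(C)C)=C[C@@H]1N(C)C | intermediate
6 | vinyl cycloadduct | C=C[C@]1(CO[Si](c2ccccc2)(c2ccccc2)C(C)(C)C)CCC(O[Si](C)(C)C(C)(C)C)=C[C@@H]1N(C)C | intermediate (not isolated)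
7 | (R)-4-{[(tert-butyldiphenylsilyl)oxy]methyl}-4-ethenylcyclohex-2-en-1-one | C=C[C@]1(CO[Si](c2ccccc2)(c2ccccc2)C(C)(C)C)CCC(=O)C=C1 | intermediate
8 | 2-bromoprop-2-en-1-ol | C=C(Br)CO | starting material
9 | tert-butyl[(2-bromoprop-2-en-1-yl)oxy]dimethylsilane | C=C(Br)CO[Si](C)(C)C(C)(C)C | intermediate
10 | tert-butyldimethyl{[2-(4,4,5,5-tetramethyl-1,3,2-dioxaborolan-2-yl)prop-2-en-1-yl]oxy}silane | C=C(CO[Si](C)(C)C(C)(C)C)B1OC(C)(C)C(C)(C)O1 | intermediate
11 | (3S,4R)-4-{[(tert-butyldiphenylsilyl)oxy]methyl}-3-{3-[(tert-butyldimethylsilyl)oxy]prop-1-en-2-yl}-4-ethenylcyclohexan-1-one | C=C[C@]1(CO[Si](c2ccccc2)(c2ccccc2)C(C)(C)C)CCC(=O)C[C@H]1C(=C)CO[Si](C)(C)C(C)(C)C | intermediate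
12 | 8α-hydroxy derivative of ketone 11 | C=C[C@]1(CO[Si](c2ccccc2)(c2ccccc2)C(C)(C)C)C[C@H](O)C(=O)C[C@H]1C(=C)CO[Si](C)(C)C(C)(C)C | intermediate
13 | 8α-triethylsilyl ether of 12 | C=C[C@]1(CO[Si](c2ccccc2)(c2ccccc2)C(C)(C)C)C[C@H](O[Si](CC)(CC)CC)C(=O)C[C@H]1C(=C)CO[Si](C)(C)C(C)(C)C | intermediate
14 | 6α-hydroxy-8α-(triethylsilyloxy) ketone | C=C[C@]1(CO[Si](c2ccccc2)(c2ccccc2)C(C)(C)C)C[C@H](O[Si](CC)(CC)CC)C(=O)[C@H](O)[C@H]1C(=C)CO[Si](C)(C)C(C)(C)C | intermediate
15 | (triphenylphosphoranylidene)ketene | O=C=C=P(c1ccccc1)(c1ccccc1)c1ccccc1 | starting material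
16 | ester ylide (O6-(triphenylphosphoranylidene)acetate of 14) | C=C[C@]1(CO[Si](c2ccccc2)(c2ccccc2)C(C)(C)C)C[C@H](O[Si](CC)(CC)CC)C(=O)[C@H](OC(=O)C=P(c2ccccc2)(c2ccccc2)c2ccccc2)[C@H]1C(=C)CO[Si](C)(C)C(C)(C)C | intermediate (not isolated)
17 | fused butenolide (7(11)-en-12,6α-olide; 8α-OTES, 15-OTBS, 14-OTBDPS) | C=C[C@]1(CO[Si](c2ccccc2)(c2ccccc2)C(C)(C)C)C[C@H](O[Si](CC)(CC)CC)C2=CC(=O)O[C@@H]2[C@H]1C(=C)CO[Si](C)(C)C(C)(C)C | intermediate
18 | silyl ketene acetal of the 7αH lactone | C=C[C@]1(CO[Si](c2ccccc2)(c2ccccc2)C(C)(C)C)C[C@H](O[Si](CC)(CC)CC)[C@H]2C=C(O[Si](C)(OCC)OCC)O[C@@H]2[C@H]1C(=C)CO[Si](C)(C)C(C)(C)C | intermediate (not isolated)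
19 | 13-(dimethylamino)-11,13-dihydro trans-lactone (C11 epimers) | C=C[C@]1(CO[Si](c2ccccc2)(c2ccccc2)C(C)(C)C)C[C@H](O[Si](CC)(CC)CC)[C@H]2C(CN(C)C)C(=O)O[C@@H]2[C@H]1C(=C)CO[Si](C)(C)C(C)(C)C | intermediate
20 | trimethylammonium iodide of 19 | C=C[C@]1(CO[Si](c2ccccc2)(c2ccccc2)C(C)(C)C)C[C@H](O[Si](CC)(CC)CC)[C@H]2C(C[N+](C)(C)C)C(=O)O[C@@H]2[C@H]1C(=C)CO[Si](C)(C)C(C)(C)C.[I-] | intermediate (not isolated)
21 | 8α-OTES, 15-OTBS, 14-OTBDPS elema-1,3,11(13)-trien-12,6α-olide | C=C[C@]1(CO[Si](c2ccccc2)(c2ccccc2)C(C)(C)C)C[C@H](O[Si](CC)(CC)CC)[C@H]2C(=C)C(=O)O[C@@H]2[C@H]1C(=C)CO[Si](C)(C)C(C)(C)C | intermediate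
22 | 8α,15-dihydroxy-14-OTBDPS elema-1,3,11(13)-trien-12,6α-olide | C=C[C@]1(CO[Si](c2ccccc2)(c2ccccc2)C(C)(C)C)C[C@H](O)[C@H]2C(=C)C(=O)O[C@@H]2[C@H]1C(=C)CO | intermediate
23 | 8α,15-diacetoxy-14-OTBDPS elema-1,3,11(13)-trien-12,6α-olide | C=C[C@]1(CO[Si](c2ccccc2)(c2ccccc2)C(C)(C)C)C[C@H](OC(C)=O)[C@H]2C(=C)C(=O)O[C@@H]2[C@H]1C(=C)COC(C)=O | intermediate
24 | CNP0240658.1, 8α,15-diacetoxy-14-hydroxyelema-1,3,11(13)-trien-12,6α-olide | C=C[C@]1(CO)C[C@H](OC(C)=O)[C@H]2C(=C)C(=O)O[C@@H]2[C@H]1C(=C)COC(C)=O | target

**Step count.** Total: 16 steps. Longest linear sequence: 14 steps (steps 1–4 and 7–16); steps 5–6 form the convergent branch.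

**Steps most likely to fail, with fallbacks**

Step 12. Hydride may be delivered to C7 from the β-face (equatorial attack), which would give the cis-fused lactone, or the butenolide may be over-reduced before the enolate is trapped. The fallback sets out from butenolide 17 and separates reduction from methylenation. Conjugate reduction with the small nucleophilic hydride NaBH4 (MeOH/THF, 0 °C), whose axial attack should place C11 equatorial, would give the 11-unsubstituted saturated trans-lactone F1. Its lithium enolate (LDA, THF, −78 °C; no ester groups are present at this stage) is then aminomethylated with N,N-dimethylmethyleneiminium iodide, which comes back to the route at Mannich base 19.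

Step 7. The β-carbon next to the quaternary centre may react sluggishly with the bulky 1,1-disubstituted alkenylrhodium species, or catalyst control of the C5 face may be insufficient. The fallback sets out from enone 7 and uses substrate-directed delivery. Fluoride desilylation (TBAF, THF) would give (R)-4-ethenyl-4-(hydroxymethyl)cyclohex-2-en-1-one F2. Its lithium alkoxide (n-BuLi) is combined with the alkenylcopper reagent made from bromide 9 (t-BuLi, then CuI) to form an alkoxy(alkenyl)cuprate, which should transfer the alkenyl group intramolecularly to C5 on the face of the CH2O group and give the 14-hydroxy ketone F3. Resilylation (TBDPSCl, imidazole) comes back to the route at ketone 11.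

Step 8. Kinetic enolisation may be incompletely regioselective (competing deprotonation at C6), which would misplace the silyl ether and later the lactone. The fallback sets out from ketone 11 and makes the regiochemistry of enolisation irrelevant. Two successive enolate hydroxylations with the same oxaziridine, without protection in between, are run: the first gives 12 together with its regioisomer, the 6α-hydroxy ketone F4, and the second (LDA, 2.2 equiv) converts both into the 6α,8α-dihydroxy ketone F5. The less hindered C8 hydroxyl is then silylated selectively (TESCl, imidazole, −40 °C), which comes back to the route at 14.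

Further compounds
F1 | step 12 | 11-unsubstituted saturated trans-lactone (7αH-12,6α-olide; 8α-OTES, 15-OTBS, 14-OTBDPS) | C=C[C@]1(CO[Si](c2ccccc2)(c2ccccc2)C(C)(C)C)C[C@H](O[Si](CC)(CC)CC)[C@H]2CC(=O)O[C@@H]2[C@H]1C(=C)CO[Si](C)(C)C(C)(C)C
F2 | step 7 | (R)-4-ethenyl-4-(hydroxymethyl)cyclohex-2-en-1-one | C=C[C@]1(CO)CCC(=O)C=C1
F3 | step 7 | 14-hydroxy ketone (11 without the TBDPS group) | C=C[C@]1(CO)CCC(=O)C[C@H]1C(=C)CO[Si](C)(C)C(C)(C)C
F4 | step 8 | 6α-hydroxy derivative of ketone 11 | C=C[C@]1(CO[Si](c2ccccc2)(c2ccccc2)C(C)(C)C)CCC(=O)[C@H](O)[C@H]1C(=C)CO[Si](C)(C)C(C)(C)C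
F5 | step 8 | 6α,8α-dihydroxy derivative of ketone 11 | C=C[C@]1(CO[Si](c2ccccc2)(c2ccccc2)C(C)(C)C)C[C@H](O)C(=O)[C@H](O)[C@H]1C(=C)CO[Si](C)(C)C(C)(C)C
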